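At each time of reading in the earlier runs, the table shows intermediate and target, not starting material. In the south-west run at 10.0 s, I see 9.4 % intermediate and 0 % target.

| flask | starting material | remark | time |
|---|---|---|---|
| north-west | 1 mM | run made earlier |  |
| south | 1.4 mM | run made earlier |  |
| south-west | 2.2 mM | run made earlier |  |
| Thursday's | 1.0 mM | a single well-mixed tank run continuously and read at steady state, 6.00 min in it on average |  |
| Friday's | 1.0 mM | one stirred flow tank at steady state, fed with the mixture as stated, mean residence time 2.0 min |  |
| Wednesday's | 1.0 mM | a closed flask charged with all of it at once and left for 2.0 min | 2.0 min |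
| Sunday's | 1.0 mM | plug flow through a tube for 2.0 min, no back-mixing | 2.0 min |

| run | time / s | intermediate / % | target / % |
|---|---|---|---|
| north-west | 15.0 | 13.5 | 2.2 |
| north-west | 30.0 | 13.8 | 3.5 |
| north-west | 50.0 | 14.6 | 4.6 |
| north-west | 60.0 | 9.3 | 4.3 |
| north-west | 80.0 | 9.5 | 5.6 |
| north-west | 90.0 | 9.6 | 6.5 |
| north-west | 120 | 5.5 | 7.4 |
| south | 10.0 | 11.8 | 0 |
| south | 12.0 | 10.4 | 0 |
| south | 20.0 | 13.6 | 0 |
| south | 25.0 | 12.0 | 2.5 |
| south | 40.0 | 11.5 | 2.1 |
| south | 60.0 | 10.6 | 5.0 |
| south | 90.0 | 8.1 | 5.6 |
| south-west | 10.0 | 9.4 | 0 |
| south-west | 12.0 | 8.3 | 0 |
| south-west | 20.0 | 9.3 | 0 |
| south-west | 25.0 | 8.9 | 0 |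
| south-west | 40.0 | 6.6 | 2.6 |
| south-west | 60.0 | 7.5 | 3.2 |
| south-west | 90.0 | 3.5 | 1.4 |

(standard deviation of a reading: 1 percentage point)

- the stated concentrations are those of everything mixed, before any reaction; amounts are the same in each set-up
- the numbers in the tables scatter with a standard deviation of 1 percentage point
- the earlier runs were made in a closed, stirred flask

* the set-up with the highest amount of intermediate at the outlet or at the end, in percent of the starting material put in ("none" if the first two lie within 2 percentage points) (Thursday's / Friday's / Wednesday's / Sunday's / none)
* amount of intermediate at the outlet or at the end, in percent of the starting material put in, Thursday's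
* amount of intermediate at the outlet or at the end, in percent of the starting material put in, Friday's
* amount of intermediate at the outlet or at the end, in percent of the starting material put in, Wednesday's
* amount of intermediate at the outlet or at the end, in percent of the starting material put in, Sunday's

I read the early rows column against column. In the north-west run, intermediate plus target averages 17.4 % over the first three rows. In the south run, the same sum averages 11.9 % over the first three rows, and in the south-west run 8.98 % over the first four. The seen share falls as the charge rises.

So I take starting material to pass first-order into intermediate while a second-order loss competes for it. I divide one rate by the other, and time drops out. At any level of starting material, the share going to intermediate is the crossing level over the sum of crossing level and present level, a form that reads like a Michaelis constant. This is a selectivity factor that depends on concentration.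

In a closed flask the level sweeps down from the charge towards zero. The mean share is then the logarithm of one plus R, over R, where R is the charge over the crossing level. The north-west average gives R of 16.3. So the crossing level, at which both ways run equally fast, reads 0.0612 mM.

As a check, that level gives 10.0 % for the south-west charge and 13.9 % for the south charge, each above the average read there. The fall with charge is followed, but my level is a rough reading.

The forecast gives 5.3 % for Thursday's, 7.9 % for Friday's, 5.9 % for Wednesday's and 5.9 % for Sunday's, and names Friday's. It has the intermediate “lost mainly second order to unseen products”. I put the second-order loss on starting material instead. A tank holds starting material below the charge, so I expect both tanks above the forecast, with the same leader.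

Friday's gives 18.2 %, Thursday's 11.4 %, Wednesday's 5.56 % and Sunday's 5.56 %, so Friday's leads.

    starting material → intermediate (k = 0.0453 s⁻¹)
    intermediate → target (k = 0.0135 s⁻¹)
    2 starting material → self-condensation product (k = 237 M⁻¹ s⁻¹)
    target ⇌ isomer of the product (K = 1.40, k = 1.01 s⁻¹)

Friday's tank holds starting material at 0.0876 mM against a charge of 1.0 mM. At that level, my crossing level gives a share of 41.1 %, more than the 17.4 % seen in the north-west run at the same charge.

Take a closed flask like Wednesday's, charged with 0.25 mM. The crossing level estimates a mean share of 39.8 % through intermediate. At 2.00 min this flask holds 12.4 % intermediate, 15.3 % target and 21.3 % isomer of the product, together 49.0 %, more than my estimate.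

(All runs were computed for substances that don't exist; scatter was added.)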